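**Retrosynthetic overview**
1. Nothing in the flavanone is built: ring A, ring C and the C2 stereocentre are bought as (2S)-pinocembrin 1. The cyclohexene ring, its side-chain stereocentre and a tertiary C–O stereocentre are bought as (1R,4R)-p-mentha-2,8-dien-1-ol 2.
2. Activation and C–O coupling: 2 → lithium alkoxide 3 → methyl carbonate 4; palladium-catalysed O-allylation of the 7-OH of 1 then gives the tertiary allyl aryl ether 5.
3. Key disconnection (aryl C6–cyclohexenyl bond): aromatic Claisen [3,3] shift of 5 through ortho-dienone 6 to the 6-terpenyl flavanone 7; the C–O centre is transferred to the new C–C centre, trans to the side chain.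
4. Last disconnection (isopropyl from isopropenyl): selective hydrogenation of 7 gives the target 8. No ring is formed in the route; only the bond between the two bought ring systems is made.

Assumption: 1 and 2 (the epimer with OH trans to isopropenyl) are bought as single enantiomers from the natural pool (propolis flavanone; terpene alcohol of the (+)-limonene/(+)-2-carene family).

**Step 1**
Reactants: 2 (1R,4R)-1-methyl-4-(prop-1-en-2-yl)cyclohex-2-en-1-ol
Product: 4 methyl (1R,4R)-1-methyl-4-(prop-1-en-2-yl)cyclohex-2-en-1-yl carbonate, via lithium alkoxide 3 (not isolated)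
Conditions: n-BuLi (1.05 equiv), THF, −78 °C; then ClCO2Me (1.2 equiv), −78 → 0 °C
Reagents that add atoms: methyl chloroformate, COC(=O)Cl; n-butyllithium, [Li]CCCC (its lithium stays only in intermediate 3)
Why: Alkoxycarbonylation of a lithium tertiary alkoxide (carbonate formation) acylates oxygen at low temperature without breaking any C–O bond at a stereocentre, so both centres of 2 are carried over unchanged.

**Step 2**
Reactants: 1 (2S)-5,7-dihydroxy-2-phenyl-2,3-dihydro-4H-chromen-4-one; 4 methyl (1R,4R)-1-methyl-4-(prop-1-en-2-yl)cyclohex-2-en-1-yl carbonate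
Product: 5 (2S)-5-hydroxy-7-{[(1R,4R)-1-methyl-4-(prop-1-en-2-yl)cyclohex-2-en-1-yl]oxy}-2-phenyl-2,3-dihydro-4H-chromen-4-one
Conditions: Pd(PPh3)4 (5 mol %), THF, 0 °C → rt; quick filtration through Et3N-washed silica
Reagents that add atoms: none
Why: Palladium-catalysed decarboxylative allylic etherification (Tsuji–Trost type): zerovalent palladium ionises the tertiary carbonate with inversion, the released methoxide deprotonates only the acidic, non-chelated 7-OH, and the phenoxide attacks the more substituted allyl terminus anti to the metal (the kinetic branched selectivity known from O-tert-prenylation of phenols), so the tertiary C–O centre is rebuilt with net retention, oxygen trans to the isopropenyl group, under neutral conditions that leave the base-labile flavanone C2 centre alone.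

**Step 3**
Reactants: 5 (2S)-5-hydroxy-7-{[(1R,4R)-1-methyl-4-(prop-1-en-2-yl)cyclohex-2-en-1-yl]oxy}-2-phenyl-2,3-dihydro-4H-chromen-4-one
Product: 7 (2S)-5,7-dihydroxy-6-[(1R,6R)-3-methyl-6-(prop-1-en-2-yl)cyclohex-2-en-1-yl]-2-phenyl-2,3-dihydro-4H-chromen-4-one, via ortho-dienone 6 (not isolated)
Conditions: PhMe, PhNEt2 (1 equiv), 110 °C, sealed tube
Reagents that add atoms: none
Why: Aromatic Claisen rearrangement, a [3,3]-sigmatropic shift that is suprafacial on the cyclohexenyl unit, forms the C6–C bond on the ring face the ether oxygen leaves, so the aryl group ends trans to the neighbouring isopropenyl group (the new stereocentre is dictated by the two centres bought in 2); migration is expected mainly to C6 because the hydrogen-bonded 5-OH/C4=O chelate fixes the C6=C7 bond, and dienone 6 enolises at once to the phenol.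

**Step 4**
Reactants: 7 (2S)-5,7-dihydroxy-6-[(1R,6R)-3-methyl-6-(prop-1-en-2-yl)cyclohex-2-en-1-yl]-2-phenyl-2,3-dihydro-4H-chromen-4-one
Product: 8 (2S)-5,7-dihydroxy-6-[(1S,6S)-3-methyl-6-(propan-2-yl)cyclohex-2-en-1-yl]-2-phenyl-2,3-dihydro-4H-chromen-4-one
Conditions: H2 (1 atm), RhCl(PPh3)3 (5 mol %), PhH–EtOH 1:1, rt
Reagents that add atoms: none
Why: Chemoselective homogeneous hydrogenation with RhCl(PPh3)3 reduces the unhindered 1,1-disubstituted isopropenyl alkene much faster than the trisubstituted ring alkene and leaves the aryl ketone and the benzylic C2–O bond intact, so no stereocentre is touched (the descriptors change from R,R to S,S only through CIP priorities).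

**Compound list**
1 | (2S)-5,7-dihydroxy-2-phenyl-2,3-dihydro-4H-chromen-4-one, (S)-pinocembrin | O=C1C[C@@H](c2ccccc2)Oc2cc(O)cc(O)c21 | starting material
2 | (1R,4R)-1-methyl-4-(prop-1-en-2-yl)cyclohex-2-en-1-ol (OH trans to isopropenyl) | C[C@]1(O)C=C[C@H](C(C)=C)CC1 | starting material
3 | lithium (1R,4R)-1-methyl-4-(prop-1-en-2-yl)cyclohex-2-en-1-olate | C[C@]1([O-])C=C[C@H](C(C)=C)CC1.[Li+] | intermediate
4 | methyl (1R,4R)-1-methyl-4-(prop-1-en-2-yl)cyclohex-2-en-1-yl carbonate | C[C@]1(OC(=O)OC)C=C[C@H](C(C)=C)CC1 | intermediate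
5 | (2S)-5-hydroxy-7-{[(1R,4R)-1-methyl-4-(prop-1-en-2-yl)cyclohex-2-en-1-yl]oxy}-2-phenyl-2,3-dihydro-4H-chromen-4-one | C[C@]1(Oc2cc(O)c3c(c2)O[C@H](c2ccccc2)CC3=O)C=C[C@H](C(C)=C)CC1 | intermediate
6 | (2S)-5-hydroxy-6-[(1R,6R)-3-methyl-6-(prop-1-en-2-yl)cyclohex-2-en-1-yl]-2-phenyl-2,3-dihydro-4H-chromene-4,7(6H)-dione (ortho-dienone, C6 transient and undefined) | CC1=C[C@@H](C2C(=O)C=C3O[C@H](c4ccccc4)CC(=O)C3=C2O)[C@H](C(C)=C)CC1 | intermediate
7 | (2S)-5,7-dihydroxy-6-[(1R,6R)-3-methyl-6-(prop-1-en-2-yl)cyclohex-2-en-1-yl]-2-phenyl-2,3-dihydro-4H-chromen-4-one (aryl and isopropenyl trans) | CC1=C[C@@H](c2c(O)cc3c(c2O)C(=O)C[C@@H](c2ccccc2)O3)[C@H](C(C)=C)CC1 | intermediate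
8 | (2S)-5,7-dihydroxy-6-[(1S,6S)-3-methyl-6-(propan-2-yl)cyclohex-2-en-1-yl]-2-phenyl-2,3-dihydro-4H-chromen-4-one (aryl and isopropyl trans) | CC1=C[C@@H](c2c(O)cc3c(c2O)C(=O)C[C@@H](c2ccccc2)O3)[C@H](C(C)C)CC1 | target

**Totals**
Total step count: 4. Longest linear sequence: 4 steps (2 → 4 → 5 → 7 → 8); 1 enters at step 2.

**Steps most likely to fail, with fallbacks**

Step 2 (highest risk). The phenoxide may attack the secondary allyl terminus, C-allylate the electron-rich ring A, or the π-allyl intermediate may lose a β-hydrogen to give a triene. Fallback: set out from 1 and 2 themselves and join them by a Lewis-acid-mediated Friedel–Crafts allylation (BF3·OEt2 on basic Al2O3, CH2Cl2, rt). The allyl cation from 2 is attacked at its secondary terminus anti to the isopropenyl group, which gives the same trans arrangement and comes back to the route at 7 after the C8 regioisomer is removed by chromatography. No new compound is made on the way (F0).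

Step 3. The 7-O ether can migrate to C8 as well as C6, and a tertiary allylic ether of an acidic phenol can ionise or lose the phenol by elimination. Fallback: set out from 1 and force the regiochemistry through the other oxygen.
- Silylate the free 7-OH (TBSCl, imidazole, DMF, 0 °C) to give (2S)-7-[tert-butyl(dimethyl)silyl]oxy-5-hydroxyflavanone F1.
- Couple F1 with carbonate 4 under Pd(PPh3)4; only the chelated 5-OH is left to react, giving the 5-O-terpenyl ether F2.
- Warm F2: its only free ortho carbon is C6, so the [3,3] shift proceeds through the ortho-dienone F3 without regiochemical choice. F3 enolises rather than undergoing a further Cope shift to C8, which would create a quaternary attachment, and gives the 7-O-silyl ether of 7, F4.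
- Desilylate with HF·pyridine in THF at 0 °C to come back to the route at 7.

Step 4. The rhodium catalyst may be slowed by the chelating hydroxy-ketone, or may isomerise the isopropenyl group into the tetrasubstituted position. Fallback: set out from 2 and move the reduction in front of the key step.
- Partially hydrogenate 2 (RhCl(PPh3)3, H2, one equivalent taken up; over-reduced material removed on AgNO3-impregnated silica) to (1R,4S)-1-methyl-4-(propan-2-yl)cyclohex-2-en-1-ol F5.
- Convert F5 through its lithium alkoxide F6 into the methyl carbonate F7 (as in step 1).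
- Couple F7 with 1 under Pd(PPh3)4 to the saturated aryl ether F8 (as in step 2).
- Claisen rearrangement of F8 through the ortho-dienone F9 (as in step 3) comes back to the route directly at 8.

**Further compounds**
F0 | step 2 | none | none
F1 | step 3 | (2S)-7-[tert-butyl(dimethyl)silyl]oxy-5-hydroxy-2-phenyl-2,3-dihydro-4H-chromen-4-one | O=C1C[C@@H](c2ccccc2)Oc2cc(O[Si](C)(C)C(C)(C)C)cc(O)c21
F2 | step 3 | (2S)-7-[tert-butyl(dimethyl)silyl]oxy-5-{[(1R,4R)-1-methyl-4-(prop-1-en-2-yl)cyclohex-2-en-1-yl]oxy}-2-phenyl-2,3-dihydro-4H-chromen-4-one | C[C@]1(Oc2cc(O[Si](C)(C)C(C)(C)C)cc3c2C(=O)C[C@@H](c2ccccc2)O3)C=C[C@H](C(C)=C)CC1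
F3 | step 3 | (2S)-7-[tert-butyl(dimethyl)silyl]oxy-6-[(1R,6R)-3-methyl-6-(prop-1-en-2-yl)cyclohex-2-en-1-yl]-2-phenyl-2,3-dihydro-4H-chromene-4,5(6H)-dione (ortho-dienone) | CC1=C[C@@H](C2C(=O)C3=C(C=C2O[Si](C)(C)C(C)(C)C)O[C@H](c2ccccc2)CC3=O)[C@H](C(C)=C)CC1
F4 | step 3 | (2S)-7-[tert-butyl(dimethyl)silyl]oxy-5-hydroxy-6-[(1R,6R)-3-methyl-6-(prop-1-en-2-yl)cyclohex-2-en-1-yl]-2-phenyl-2,3-dihydro-4H-chromen-4-one | CC1=C[C@@H](c2c(O[Si](C)(C)C(C)(C)C)cc3c(c2O)C(=O)C[C@@H](c2ccccc2)O3)[C@H](C(C)=C)CC1
F5 | step 4 | (1R,4S)-1-methyl-4-(propan-2-yl)cyclohex-2-en-1-ol | C[C@]1(O)C=C[C@H](C(C)C)CC1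
F6 | step 4 | lithium (1R,4S)-1-methyl-4-(propan-2-yl)cyclohex-2-en-1-olate | C[C@]1([O-])C=C[C@H](C(C)C)CC1.[Li+]
F7 | step 4 | methyl (1R,4S)-1-methyl-4-(propan-2-yl)cyclohex-2-en-1-yl carbonate | C[C@]1(OC(=O)OC)C=C[C@H](C(C)C)CC1
F8 | step 4 | (2S)-5-hydroxy-7-{[(1R,4S)-1-methyl-4-(propan-2-yl)cyclohex-2-en-1-yl]oxy}-2-phenyl-2,3-dihydro-4H-chromen-4-one | C[C@]1(Oc2cc(O)c3c(c2)O[C@H](c2ccccc2)CC3=O)C=C[C@H](C(C)C)CC1
F9 | step 4 | (2S)-5-hydroxy-6-[(1S,6S)-3-methyl-6-(propan-2-yl)cyclohex-2-en-1-yl]-2-phenyl-2,3-dihydro-4H-chromene-4,7(6H)-dione (ortho-dienone) | CC1=C[C@@H](C2C(=O)C=C3O[C@H](c4ccccc4)CC(=O)C3=C2O)[C@H](C(C)C)CC1
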